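The runs were generated by integration for substances that don't exist, noise included.

The trap here is to reach for a full rate law when the question turns on one ratio.

| setting | Monday's | Saturday's | Friday's | dawn | summer | spring |
|---|---|---|---|---|---|---|
| starting material | 0.019 M | 0.019 M | 0.019 M | 0.019 M (fed, over 2.0 min) | 0.019 M | 0.019 M |
| second substrate | 0.095 M | 0.095 M | 0.095 M | 0.0950 M | 0.0950 M | 0.0950 M |
| third substrate | 0.038 M | 0.025 M | 0.057 M | 0.0380 M | 0.0380 M | 0.0380 M (fed, over 2.0 min) |
| gas | 2.4 mM (held) | 2.4 mM (held) | 2.4 mM (held) | 2.4 mM (held) | 2.4 mM (held) | 2.4 mM (held) |
| remark | run made earlier | run made earlier | run made earlier | all else is in the flask from the start; the feed brings no volume worth counting | everything together at the start | all else is in the flask from the start; the feed brings no volume worth counting |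
| time |  |  |  | 10 min | 10 min | 10 min |

| run | time / min | isomer of the product / % | target / % |
|---|---|---|---|
| Monday's | 0.833 | 0.6 | 10.1 |
| Monday's | 2.00 | 3.6 | 23.0 |
| Monday's | 4.00 | 8.0 | 46.8 |
| Monday's | 6.00 | 13.2 | 64.7 |
| Saturday's | 0.833 | 2.8 | 9.4 |
| Saturday's | 2.00 | 3.1 | 24.4 |
| Saturday's | 4.00 | 7.6 | 48.9 |
| Saturday's | 6.00 | 10.8 | 69.6 |
| Friday's | 0.500 | 0.1 | 5.6 |
| Friday's | 1.00 | 2.1 | 9.6 |
| Friday's | 2.50 | 3.6 | 26.0 |
| Friday's | 6.00 | 11.3 | 57.8 |

(each reading ± 1 percentage point)

* the flask that comes out highest in amount of isomer of the product, in percent of the starting material charged; "all alike" if 1.5 percentage points covers them all (dawn / summer / spring / all alike)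
* amount of isomer of the product at the end, in percent of the starting material charged, dawn
* amount of isomer of the product at the end, in percent of the starting material charged, summer
* amount of isomer of the product at the end, in percent of the starting material charged, spring

- at the start none of the gas is in solution

I pool the last reading of each run. Isomer over isomer plus target gives φ = 15.5%, the isomer share, a selectivity. By rising third substrate the runs give 13.4%, 16.9% and 16.4%, so I read no clear trend through their scatter. The end isomer is then φ times the conversion.

Monday's run gives the conversion rate r, in fractions of the charge: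

r = 77.9% / 6.00 min = 0.130 min⁻¹

One extreme is a straight line (zero order). It finishes in 7.70 min, sooner than 10 min, and gives φ itself.

The other extreme is first order with constant r. It leaves 27.3% and gives 11.3%. But it puts 45.8% left at 6.00 min, where Monday's run shows 22.1%. So I go round again, taking the constant from Monday's last two readings:

k = 0.358 min⁻¹, left at the end 5.28%, isomer 14.7%

Dawn's feed delays the clock by about 1.00 min, which lowers this to 14.4%. The band is 1.1 percentage points wide, narrower than the margin of 1.5 points. I commit to equal flasks near 15.0%. Spring begins with no third substrate, which no run shows, so φ is an assumption there.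

The forecast says all alike, with 16%, 16% and 16% for dawn, summer and spring: “Feeding either component should therefore barely change selectivity.” Its number stands above my band.

The flasks give all alike: dawn 14.8%, summer 14.9%, spring 14.9%.

    starting material + reagent → target (k = 38.1 M⁻¹ s⁻¹)
    second substrate + reagent → second product (k = 16.3 M⁻¹ s⁻¹)
    third substrate + reagent → third product (k = 18.0 M⁻¹ s⁻¹)
    target ⇌ isomer of the product (K = 0.180, k = 0.00617 s⁻¹)
    2 second substrate → homo dimer (k = 0.0440 M⁻¹ s⁻¹)
    gas ⇌ reagent, rate k6*(csat - [reagent]) (kL = 0.0622 s⁻¹)

In dawn, target and isomer relax into each other, by that step alone and both ways together, with a half-life of 0.286 min, far shorter than the 10 min allowed. Dawn's end holds 83.7% target beside 14.8% isomer, a ratio of 0.177 beside the constant K of 0.18, and an isomer share of 15.0% beside my φ of 15.5%.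

Now dawn read at 4.0 min: with the same delay I expect 38.9% converted, and φ makes that 6.03% isomer. The computed flask holds 5.89% with 55.5% starting material left, so its conversion of 44.5% stands above my figure, while its isomer share of 13.2% stands below φ, and the two misses offset.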